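**Plan**

- Retrosynthesis: the acetate C–O bond is cut first. Then the ring bond between the oxygen-bearing carbon and the ring CH2 is cut together with the C–Br bond of the neighbouring CHBr (retro bromo-Prins), which opens the cyclohexane to the acyclic γ-bromoenal 8. Enal 8 goes back to 1-methoxydiene 6, vinyl ketone 5, α-chloroaldehyde 3 and 3,3-dimethylpent-4-enal 2.
- Forward: the C7 aldehyde is chlorinated, extended by a vinyl and a methoxymethylidene unit, and brominated to the enal. The only ring, the cyclohexane, closes in step 7, and acetylation ends the route.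
- Enabling feature: the 1,3-cis O–CH–CH2–CH–Br array of the six-membered ring. Its oxygen-bearing carbon sits on the alkylidene carbon and its bromine-bearing carbon sits on the CMe2 carbon, so the array is an aldehyde plus a CH2=CH–CMe2 group. That vinyl group has no allylic hydrogen, so only halide capture can end the cation.
- Stereochemistry: the C–Cl centre comes from enamine-catalysed α-chlorination. In the chair of the ring closure it sits axial (allylic strain with the CH2Br arm) and sets the carbinol and C–Br centres. The alkene geometry is fixed at the enal stage (CH2Br trans to CHO).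

Key step: step 7

Remark: ester 1 is taken as the commercial starting material. The sense of induction in step 2 follows the usual enamine model (attack anti to the benzyl group); the antipodal catalyst is available if the opposite sense is found.

**Step 1**
Reactants: 1 methyl 3,3-dimethylpent-4-enoate
Product: 2 3,3-dimethylpent-4-enal
Conditions: DIBAL-H (1.05 equiv), CH2Cl2, −78 °C; aqueous work-up
Reagents that add atoms: none
Why: DIBAL-H partial reduction of an ester, in which the aluminium hemiacetal is stable at −78 °C and releases the aldehyde only on work-up; no stereocentre is formed.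

**Step 2**
Reactants: 2 3,3-dimethylpent-4-enal
Product: 3 (2S)-2-chloro-3,3-dimethylpent-4-enal
Conditions: (5S)-5-benzyl-2,2,3-trimethylimidazolidin-4-one·TFA (10 mol%), 2,3,4,5,6,6-hexachlorocyclohexa-2,4-dien-1-one (1.2 equiv), acetone, −30 °C; cold pentane, filtration, used at once
Reagents that add atoms: 2,3,4,5,6,6-hexachlorocyclohexa-2,4-dien-1-one, O=C1C(Cl)=C(Cl)C(Cl)=C(Cl)C1(Cl)Cl
Why: Organocatalytic enamine α-chlorination of an aldehyde, in which the E-enamine should be chlorinated on the face remote from the benzyl group to set the (S)-C–Cl centre, and the quaternary β-carbon slows later enolisation.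

**Step 3**
Reactants: 3 (2S)-2-chloro-3,3-dimethylpent-4-enal
Product: 4 (4S)-4-chloro-5,5-dimethylhepta-1,6-dien-3-ol (both C3 epimers)
Conditions: CH2=CHMgBr (1.2 equiv), THF, −78 °C, then H2O
Reagents that add atoms: vinylmagnesium bromide, C=C[Mg]Br
Why: Grignard 1,2-addition to the α-chloroaldehyde at −78 °C should outrun enolisation, and the new carbinol centre, formed as a mixture, is erased in step 4.

**Step 4**
Reactants: 4 (4S)-4-chloro-5,5-dimethylhepta-1,6-dien-3-ol
Product: 5 (4S)-4-chloro-5,5-dimethylhepta-1,6-dien-3-one
Conditions: Dess–Martin periodinane (1.3 equiv), CH2Cl2, 0 °C to rt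
Reagents that add atoms: none
Why: Dess–Martin oxidation of the allylic alcohol proceeds under non-basic conditions, so the enolisable C–Cl centre next to the new ketone should keep its configuration.

**Step 5**
Reactants: 5 (4S)-4-chloro-5,5-dimethylhepta-1,6-dien-3-one
Product: 6 (4S)-4-chloro-3-(methoxymethylidene)-5,5-dimethylhepta-1,6-diene (E/Z mixture at the enol ether)
Conditions: Ph3P+CH2OMe Cl− (1.5 equiv), KHMDS (1.4 equiv), THF, 0 °C; then 5, −78 °C to 0 °C
Reagents that add atoms: (methoxymethyl)triphenylphosphonium chloride, COC[P+](c1ccccc1)(c1ccccc1)c1ccccc1.[Cl-]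
Why: Wittig methoxymethylenation of the ketone carbonyl gives the 2-substituted 1-methoxybuta-1,3-diene, the cold addition being chosen to favour 1,2-olefination over enolisation at the C–Cl carbon; the enol ether geometry is irrelevant because it is lost in step 6.

**Step 6**
Reactants: 6 (4S)-4-chloro-3-(methoxymethylidene)-5,5-dimethylhepta-1,6-diene
Product: 8 (2Z)-4-bromo-2-[(1S)-1-chloro-2,2-dimethylbut-3-en-1-yl]but-2-enal, via methyl hemiacetal 7 (not isolated)
Conditions: NBS (1.05 equiv), THF–H2O (4:1), −20 °C to 0 °C
Reagents that add atoms: N-bromosuccinimide, O=C1CCC(=O)N1Br; water, O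
Why: Electrophilic γ-bromination of a dienol ether, in which Br+ adds to the unhindered terminal CH2, water hydrolyses the resulting oxocarbenium ion, and the s-trans diene together with the thermodynamic preference of 2-substituted enals should place CH2Br trans to CHO.

**Step 7**
Reactants: 8 (2Z)-4-bromo-2-[(1S)-1-chloro-2,2-dimethylbut-3-en-1-yl]but-2-enal
Product: 9 (1S,2Z,3R,5R)-5-bromo-2-(2-bromoethylidene)-3-chloro-4,4-dimethylcyclohexan-1-ol
Conditions: TiBr4 (1.2 equiv), CH2Cl2, −78 °C to −40 °C; cold aqueous quench
Reagents that add atoms: titanium tetrabromide, Br[Ti](Br)(Br)Br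
Why: TiBr4 binds the aldehyde oxygen of 8, the vinyl group attacks the carbonyl carbon through its terminal CH2 (Markovnikov sense), and the secondary cation next to the CMe2 carbon collapses with bromide from the titanium ate complex, so that the C–C bond, the C–O centre and the C–Br centre arise together. The closest known reaction type is the halo-Prins (carbonyl–olefin) cyclisation of alkenyl aldehydes to cis-3-halocyclohexanols with titanium or aluminium halides. The cyclohexane closes 6-exo-trig at the C=O and 6-endo-trig at the vinyl group through a chair. The carbinol centre is controlled by the C–Cl centre: allylic 1,3-strain with the CH2Br arm of the enal alkene forces Cl axial, and the titanium-bound oxygen then takes the equatorial site (s-cis enal) to avoid a syn-diaxial O/Cl contact, which places O trans to Cl. The C–Br centre is controlled by the same axial Cl, which screens the axial face of the cation, so bromide should enter equatorially, cis to O and trans to Cl. The step needs 1,2- over 1,4-attack (the substituted β-carbon would demand a 6-endo closure onto the enal), halide capture over rearrangement (no allylic hydrogen, so no ene outlet, and the only aligned migrating group, the axial methyl, would leave a cation beside C–Cl), and intact allylic halides (−78 °C, with the enal keeping them electron-poor until the ring has formed).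

**Step 8**
Reactants: 9 (1S,2Z,3R,5R)-5-bromo-2-(2-bromoethylidene)-3-chloro-4,4-dimethylcyclohexan-1-ol
Product: 10 (1S,2Z,3R,5R)-5-bromo-2-(2-bromoethylidene)-3-chloro-4,4-dimethylcyclohexyl acetate
Conditions: Ac2O (1.5 equiv), Sc(OTf)3 (2 mol%), MeCN, −20 °C to 0 °C
Reagents that add atoms: acetic anhydride, CC(=O)OC(C)=O
Why: Lewis acid-catalysed O-acylation of the secondary alcohol with retention at carbon, under non-nucleophilic conditions so that no pyridine-type base can quaternise the allylic bromide.

**Compound list**

1 | methyl 3,3-dimethylpent-4-enoate | COC(=O)CC(C)(C)C=C | starting material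
2 | 3,3-dimethylpent-4-enal | O=CCC(C)(C)C=C | intermediate
3 | (2S)-2-chloro-3,3-dimethylpent-4-enal | C=CC(C)(C)[C@H](Cl)C=O | intermediate
4 | (4S)-4-chloro-5,5-dimethylhepta-1,6-dien-3-ol (C3 epimers) | C=CC(C)(C)[C@H](Cl)C(O)C=C | intermediate
5 | (4S)-4-chloro-5,5-dimethylhepta-1,6-dien-3-one | C=CC(C)(C)[C@H](Cl)C(=O)C=C | intermediate
6 | (4S)-4-chloro-3-(methoxymethylidene)-5,5-dimethylhepta-1,6-diene (E/Z) | C=CC(C)(C)[C@H](Cl)C(=COC)C=C | intermediate
7 | (2Z)-4-bromo-2-[(1S)-1-chloro-2,2-dimethylbut-3-en-1-yl]-1-methoxybut-2-en-1-ol (methyl hemiacetal) | C=CC(C)(C)[C@H](Cl)/C(C(O)OC)=C\CBr | intermediate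
8 | (2Z)-4-bromo-2-[(1S)-1-chloro-2,2-dimethylbut-3-en-1-yl]but-2-enal | C=CC(C)(C)[C@H](Cl)/C(C=O)=C\CBr | intermediate
9 | (1S,2Z,3R,5R)-5-bromo-2-(2-bromoethylidene)-3-chloro-4,4-dimethylcyclohexan-1-ol | O[C@H]1C[C@@H](Br)C(C)(C)[C@H](Cl)/C1=C\CBr | intermediate
10 | (1S,2Z,3R,5R)-5-bromo-2-(2-bromoethylidene)-3-chloro-4,4-dimethylcyclohexyl acetate | CC(=O)O[C@H]1C[C@@H](Br)C(C)(C)[C@H](Cl)/C1=C\CBr | target

**Totals**

Total step count: 8. Longest linear sequence: 8 steps (1 to 10).

**Steps most likely to fail**

Step 7 (ring closure). The TiBr4-bound conjugated aldehyde may be too weak an electrophile for the hindered vinyl group. The secondary cation may also undergo a 1,2-methyl shift before bromide capture, or the allylic C–Cl may exchange halide with the Lewis acid on warming. The fallback sets out from 8 and returns at 10, bypassing 9. Enal 8 is treated with Ac2O and catalytic FeCl3 at 0 °C to give the geminal diacetate (2Z)-4-bromo-2-[(1S)-1-chloro-2,2-dimethylbut-3-en-1-yl]but-2-ene-1,1-diyl diacetate F1. Ionisation of F1 with SnBr4 in CH2Cl2 at −78 °C gives an O-acetyl oxocarbenium ion, a stronger electrophile than the aldehyde complex. Closure through the same chair and bromide capture should then give acetate 10 directly.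

Step 5 (methoxymethylenation). The basic ylide may enolise the ketone at the C–Cl carbon, with loss of enantiopurity, or add in conjugate fashion to the vinyl ketone and start oligomerisation.

Step 2 (α-chlorination). Enamine formation from the β-quaternary aldehyde may be slow, face selectivity may be incomplete, and the labile α-chloroaldehyde may lose configuration during isolation. The fallback sets out from 1 and returns at 3, bypassing 2. Ester 1 is saponified (LiOH, THF–H2O) to 3,3-dimethylpent-4-enoic acid F2. Its mixed pivalic anhydride (PivCl, Et3N) acylates lithiated (S)-4-benzyloxazolidin-2-one to give the imide (4S)-4-benzyl-3-(3,3-dimethylpent-4-enoyl)-1,3-oxazolidin-2-one F3. Enolisation with NaHMDS at −78 °C and chlorination with NCS anti to the benzyl group should give (4S)-4-benzyl-3-[(2S)-2-chloro-3,3-dimethylpent-4-enoyl]-1,3-oxazolidin-2-one F4; its diastereomers are separable, so configurational purity can be secured by chromatography. LiBH4 reduction releases (2S)-2-chloro-3,3-dimethylpent-4-en-1-ol F5, and Dess–Martin oxidation of F5 gives 3.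

**Further compounds**

F1 | step 7 | (2Z)-4-bromo-2-[(1S)-1-chloro-2,2-dimethylbut-3-en-1-yl]but-2-ene-1,1-diyl diacetate | C=CC(C)(C)[C@H](Cl)/C(C(OC(C)=O)OC(C)=O)=C\CBr
F2 | step 2 | 3,3-dimethylpent-4-enoic acid | C=CC(C)(C)CC(=O)O
F3 | step 2 | (4S)-4-benzyl-3-(3,3-dimethylpent-4-enoyl)-1,3-oxazolidin-2-one | C=CC(C)(C)CC(=O)N1[C@@H](Cc2ccccc2)COC1=O
F4 | step 2 | (4S)-4-benzyl-3-[(2S)-2-chloro-3,3-dimethylpent-4-enoyl]-1,3-oxazolidin-2-one | C=CC(C)(C)[C@H](Cl)C(=O)N1[C@@H](Cc2ccccc2)COC1=O
F5 | step 2 | (2S)-2-chloro-3,3-dimethylpent-4-en-1-ol | C=CC(C)(C)[C@H](Cl)CO
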